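(Readings and results were generated by integration from invented constants; the scatter is artificial.)

I count D, E and L in fractions of the D charged, and X in equivalents.

| setting | grey | violet | Sunday's | Wednesday's | Thursday's |
|---|---|---|---|---|---|
| D | 0.0010 M | 0.0010 M | 0.0010 M | 0.0010 M | 0.0010 M (fed, over 3.0 min) |
| X | 1 equiv | 0.50 equiv | 1.00 equiv (fed, over 3.0 min) | 1.00 equiv | 1.00 equiv |
| G | 0.53 mM (held) | 0.53 mM (held) | 0.53 mM (held) | 0.53 mM (held) | 0.53 mM (held) |
| remark | run made earlier | run made earlier | all else is in the flask from the start; the feed brings no volume worth counting | everything together at the start | all else is in the flask from the start; the feed brings no volume worth counting |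
| time |  |  | 4.0 min | 4.0 min | 4.0 min |

- grey (time / min: E / %, L / %): 0.667: 22.1, 18.2; 1.33: 22.3, 19.2; 2.00: 22.5, 18.4; 2.50: 23.4, 19.4
- violet (time / s: E / %, L / %): 10.0: 17.5, 6.1; 15.0: 19.8, 8.2; 25.0: 21.2, 9.4

(standard deviation of a reading: 0.5 percentage points)

- the flask with the highest share of E in E plus L ("all alike" if they lie within 1.5 percentage points) (Sunday's / Wednesday's / Thursday's / all alike)
- share of E in E plus L at the end, Sunday's
- share of E in E plus L at the end, Wednesday's
- share of E in E plus L at the end, Thursday's

- percent here means D units held: one Z counts as two
- at the start none of J is dissolved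
- the numbers in the tables scatter with a standard deviation of 0.5 percentage points
- steps that have been proposed: D + J -> E; G <-> J; D + E -> Z; X + J -> Q; D + X -> L

The shortest time I can read is D's life. In the violet run L stands at 6.1% after 10.0 s and at 9.4% after 25.0 s. That ratio of 0.649 lies near the 0.632 of one first-order time constant, so I take 10.0 s as D's life. The next rung is the grey run's first reading at 0.667 min, which is later than that life. There E and L read 22.1% and 18.2%, and at 2.50 min they read 23.4% and 19.4%. The slowest rung is the feed of 3.0 min, far longer than D's life.

The grey and violet runs hold X at 1 equiv and 0.50 equiv, no excess over D, and J may take X too, so I freeze no concentration of X. I freeze a ratio read from the last reading of each run instead: L per equivalent of X charged. The violet run then gives 0.188, and the grey run gives 0.194. This is my L price: the fraction of the D charged that ends as L per equivalent of X put beside D.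

Wednesday's repeats the grey run, so I expect a share of 54.7%. In Sunday's, the feed has brought 0.0556 equivalents within D's life. The price then gives L of 1.04%, and with the grey E the share is 95.7%. In Thursday's, each portion of D meets the X standing when it arrives. No reading shows X, so I put Thursday's between the other two.

The forecast has Sunday's first, with 92%, 54.6% and 63% for Sunday's, Wednesday's and Thursday's, holding of Thursday's that “L keeps competing with J throughout”.

    D + J → E (k = 79.0 L mol⁻¹ s⁻¹)
    G ⇌ J, rate k2*(csat - [J]) (kL = 7.20 s⁻¹)
    D + E → Z (k = 160 L mol⁻¹ s⁻¹)
    X + J → Q (k = 53.0 L mol⁻¹ s⁻¹)
    D + X → L (k = 22.0 L mol⁻¹ s⁻¹)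

The flask puts Sunday's first, with 93.5% for Sunday's, 54.6% for Wednesday's and 83.8% for Thursday's. In Thursday's, mean X over the first 3.0 min is 0.189 of its charge. The price turns that into L of 3.56%, and Thursday's holds 4.52%. Sunday's holds 1.63% against my 1.04%. A neighbour of Sunday's with 0.250 equiv of X fed over the same time has 0.0139 equivalents on hand within D's life. The price gives L of 0.261%, and that flask holds 0.416%.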